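**Strategy**

Thiocladospolide F is cut at sulfur into two identical twelve-membered ene-diones (ring atoms O1, lactone C2, C3, C4, ketone C5, carbinol C6, C7–C11, methyl-bearing C12), rejoined at the end by double sulfa-Michael addition at C3. Each ring is closed at C6–C7. The key step exploits the α-ketol: C6 is both carbinol and α-carbon of the C5 ketone, so a C5=C6 enediolate attacks the C7 terminus of a C7–C9 π-allylpalladium under a chiral ligand. One operation forms the macrocycle, the C6–C7 bond and the C6 stereocenter at the final oxidation level; its precursor is an open-chain O-silyl O-acetyl enediol dienoate carrying an allylic acetate.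

Key step: step 5

Assumption: sulfide is taken to add to the C3=C4 bond of the macrocyclic ene-dione on the ring face that gives the 3,6-cis (3S) adduct, the reversible addition allowing equilibration towards it; the catalyst-controlled fallback covers the other case.

**Route**

Step 1
Reactants: 1 (R)-hex-5-en-2-ol; 2 (Z)-but-2-ene-1,4-diyl diacetate
Product: 3 (R,E)-6-hydroxyhept-2-en-1-yl acetate
Conditions: second-generation Hoveyda–Grubbs catalyst (3 mol%), 2 (2 equiv), CH2Cl2, 40 °C
Reagents that add atoms: none
Why: Olefin cross-metathesis of a terminal alkene with an excess of the symmetrical internal diacetate should give the E-allylic acetate, the free alcohol being tolerated and the carbinol center untouched.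

Step 2
Reactants: 4 furan-2-ylmethyl acetate
Product: 7 (E)-5-acetoxy-4-oxopent-2-enoic acid, via Z-keto-enal 5 (not isolated), via E-keto-enal 6 (not isolated)
Conditions: NBS, NaHCO3, acetone/H2O, −15 °C; pyridine, rt; then NaClO2, NaH2PO4, 2-methyl-2-butene, t-BuOH/H2O, 0 °C to rt
Reagents that add atoms: water (O); sodium chlorite ([Na+].[O-]Cl=O)
Why: Bromonium-induced oxidative ring opening of the 2-substituted furan (a masked 4-oxo-2-enal) should give the Z-keto-enal, pyridine isomerizes it to the E isomer, and Pinnick oxidation then converts only the aldehyde into the acid.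

Step 3
Reactants: 3 (R,E)-6-hydroxyhept-2-en-1-yl acetate; 7 (E)-5-acetoxy-4-oxopent-2-enoic acid
Product: 8 (2R,5E)-7-acetoxyhept-5-en-2-yl (E)-5-acetoxy-4-oxopent-2-enoate
Conditions: EDC·HCl, DMAP (10 mol%), CH2Cl2, 0 °C
Reagents that add atoms: none
Why: Steglich-type carbodiimide esterification acylates the secondary alcohol without breaking its C–O bond, so the R configuration is retained, and catalytic DMAP at 0 °C should spare the ene-dione.

Step 4
Reactants: 8 (2R,5E)-7-acetoxyhept-5-en-2-yl (E)-5-acetoxy-4-oxopent-2-enoate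
Product: 9 (2R,5E)-7-acetoxyhept-5-en-2-yl (2E,4Z)-5-acetoxy-4-[(tert-butyldimethylsilyl)oxy]penta-2,4-dienoate
Conditions: TBSOTf (1.1 equiv), Et3N, CH2Cl2, −78 to 0 °C
Reagents that add atoms: tert-butyldimethylsilyl trifluoromethanesulfonate (CC(C)(C)[Si](C)(C)OS(=O)(=O)C(F)(F)F)
Why: Soft enolization with silyl triflate and amine can occur only at the acetoxymethyl carbon of the ketone (the other α-carbon is vinylic) and should give the Z-configured 2-silyloxy diene by minimizing allylic 1,3-strain.

Step 5
Reactants: 9 (2R,5E)-7-acetoxyhept-5-en-2-yl (2E,4Z)-5-acetoxy-4-[(tert-butyldimethylsilyl)oxy]penta-2,4-dienoate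
Product: 10 (3E,6S,8E,12R)-12-methyl-2,5-dioxo-1-oxacyclododeca-3,8-dien-6-yl acetate
Conditions: Pd2(dba)3·CHCl3 (5 mol%), (R,R)-N,N′-(cyclohexane-1,2-diyl)bis[2-(diphenylphosphanyl)-1-naphthamide] (12 mol%), tetrabutylammonium difluorotriphenylsilicate (TBAT, 1.1 equiv), 1,4-dioxane, 9 added over 12 h to 0.002 M, 40 °C, degassed
Reagents that add atoms: none
Why: Proposed new method: zerovalent palladium ionizes the allylic acetate of 9 to a syn π-allyl complex spanning C7–C9 while fluoride from TBAT cleaves the silyl enol ether to the C5=C6 O-acetyl enediolate, whose carbon C6 attacks the unsubstituted terminus C7 in an outer-sphere Tsuji–Trost alkylation. The closest known reactions are the palladium-catalyzed asymmetric allylic alkylation of acyclic 1,2-enediol derivatives to α-acyloxy ketones with a tertiary stereocenter, the fluoride-triggered allylation of enol silanes, and the Tsuji–Trost macrocyclization of stabilized carbanions; their union in one ring closure is what is new. The twelve-membered ring closes by attack at the distal allyl terminus (endo with respect to the allyl unit), which leaves the E-configured C8=C9 olefin inside the ring, rather than at C9, which would give a ten-membered ring with a vinyl branch. The C6 configuration is controlled by the chiral ligand, which differentiates the faces of the Z-enediolate; the (R,R) ligand is assumed to give 6S by analogy with the acyclic series, its mirror image being used otherwise, and the remote C12 center is expected to exert little bias. The step needs C- over O-alkylation, C6 over C5 alkylation (no O-to-O acetyl migration), C7 over C9 attack and ring closure over oligomerization; these should be secured by the soft ligand-bound π-allyl, by C5 being a fully substituted site whose alkylation would require an eleven-membered ring, by the preference of the ligand pocket for the CH2 terminus, and by slow addition at high dilution.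

Step 6
Reactants: 10 (3E,6S,8E,12R)-12-methyl-2,5-dioxo-1-oxacyclododeca-3,8-dien-6-yl acetate (two equivalents)
Product: 12 3,3'-thiobis[(3S,6S,8E,12R)-6-acetoxy-12-methyl-1-oxacyclododec-8-ene-2,5-dione], via thiol 11 (not isolated)
Conditions: Na2S·9H2O (0.5 equiv), AcOH (1.0 equiv), THF/H2O, 0 °C, closed flask
Reagents that add atoms: sodium sulfide, used as its nonahydrate ([Na+].[Na+].[S-2])
Why: In this double sulfa-Michael addition hydrosulfide should attack C3 (β to the C5 ketone) of one ene-dione and the resulting thiol 11 the C3 of a second; each new C3 center is set by substrate control through attack on the exposed face of the C3=C4 bond of the conformationally biased ring to give the 3,6-cis (3S) adduct, and the reversibility of the addition under acetate buffering should let the mixture settle on this epimer.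

Step 7
Reactants: 12 3,3'-thiobis[(3S,6S,8E,12R)-6-acetoxy-12-methyl-1-oxacyclododec-8-ene-2,5-dione]
Product: 13 3,3'-thiobis[(3S,6S,12R)-6-acetoxy-12-methyl-1-oxacyclododecane-2,5-dione]
Conditions: dipotassium azodicarboxylate (KO2CN=NCO2K, excess, in portions), AcOH, MeOH/CH2Cl2, 0 °C to rt
Reagents that add atoms: none
Why: Diimide generated in situ should deliver hydrogen in a concerted syn fashion to the two isolated C8=C9 bonds without a metal catalyst, so the sulfide does not interfere, ketones and esters are inert, and the acidic medium disfavors retro-sulfa-Michael cleavage.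

Step 8
Reactants: 13 3,3'-thiobis[(3S,6S,12R)-6-acetoxy-12-methyl-1-oxacyclododecane-2,5-dione]
Product: 14 thiocladospolide F, 3,3'-thiobis[(3S,6S,12R)-6-hydroxy-12-methyl-1-oxacyclododecane-2,5-dione]
Conditions: Sc(OTf)3 (20 mol%), MeOH/H2O (4:1), rt
Reagents that add atoms: none
Why: Lewis-acid-catalyzed methanolysis is accelerated by chelation between each acetate and its adjacent C5 ketone, so the two α-keto acetates should be cleaved without base, leaving the lactones, the β-keto sulfide and the epimerizable C6 and C3 centers intact.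

**Compound list**

1 | (R)-hex-5-en-2-ol | C[C@@H](O)CCC=C | starting material
2 | (Z)-but-2-ene-1,4-diyl diacetate | CC(=O)OC/C=C\COC(C)=O | starting material
3 | (R,E)-6-hydroxyhept-2-en-1-yl acetate | C[C@@H](O)CC/C=C/COC(C)=O | intermediate
4 | furan-2-ylmethyl acetate (furfuryl acetate) | CC(=O)OCc1ccco1 | starting material
5 | Z-keto-enal: (Z)-5-acetoxy-4-oxopent-2-enal, not isolated | CC(=O)OCC(=O)/C=C\C=O | intermediate
6 | E-keto-enal: (E)-5-acetoxy-4-oxopent-2-enal, not isolated | CC(=O)OCC(=O)/C=C/C=O | intermediate
7 | (E)-5-acetoxy-4-oxopent-2-enoic acid | CC(=O)OCC(=O)/C=C/C(=O)O | intermediate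
8 | (2R,5E)-7-acetoxyhept-5-en-2-yl (E)-5-acetoxy-4-oxopent-2-enoate | C[C@H](CC/C=C/COC(C)=O)OC(=O)/C=C/C(=O)COC(C)=O | intermediate
9 | (2R,5E)-7-acetoxyhept-5-en-2-yl (2E,4Z)-5-acetoxy-4-[(tert-butyldimethylsilyl)oxy]penta-2,4-dienoate | C[C@H](CC/C=C/COC(C)=O)OC(=O)/C=C/C(O[Si](C)(C)C(C)(C)C)=C/OC(C)=O | intermediate
10 | (3E,6S,8E,12R)-12-methyl-2,5-dioxo-1-oxacyclododeca-3,8-dien-6-yl acetate | C[C@@H]1CC/C=C/C[C@H](OC(C)=O)C(=O)/C=C/C(=O)O1 | intermediate
11 | thiol: (3S,6S,8E,12R)-12-methyl-2,5-dioxo-3-sulfanyl-1-oxacyclododec-8-en-6-yl acetate, not isolated | C[C@@H]1CC/C=C/C[C@H](OC(C)=O)C(=O)C[C@H](S)C(=O)O1 | intermediate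
12 | 3,3'-thiobis[(3S,6S,8E,12R)-6-acetoxy-12-methyl-1-oxacyclododec-8-ene-2,5-dione] | C[C@@H]1CC/C=C/C[C@H](OC(C)=O)C(=O)C[C@H](S[C@H]2CC(=O)[C@@H](OC(C)=O)C/C=C/CC[C@@H](C)OC2=O)C(=O)O1 | intermediate
13 | 3,3'-thiobis[(3S,6S,12R)-6-acetoxy-12-methyl-1-oxacyclododecane-2,5-dione] | C[C@@H]1CCCCC[C@H](OC(C)=O)C(=O)C[C@H](S[C@H]2CC(=O)[C@@H](OC(C)=O)CCCCC[C@@H](C)OC2=O)C(=O)O1 | intermediate
14 | thiocladospolide F, 3,3'-thiobis[(3S,6S,12R)-6-hydroxy-12-methyl-1-oxacyclododecane-2,5-dione] | C[C@@H]1CCCCC[C@H](O)C(=O)C[C@H](S[C@H]2CC(=O)[C@@H](O)CCCCC[C@@H](C)OC2=O)C(=O)O1 | target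

**Step count**

Total steps: 8. Longest linear sequence: 7 steps (steps 1, 3, 4, 5, 6, 7, 8; equally 2, 3, 4, 5, 6, 7, 8).

**Steps most likely to fail**

Step 5 (Proposed new method). What may go wrong: intermolecular allylation may outrun ring closure and give oligomers; O-to-O acetyl migration in the enediolate may divert alkylation to C5; or the enolate faces may be poorly differentiated in the macrocyclic transition state. The fallback makes the C6–C7 bond in open-chain form and closes the ring at the lactone instead. It sets out from 7 (and uses 3) and returns at 10. Acid 7 is esterified (Boc2O, catalytic DMAP, t-BuOH) to tert-butyl (E)-5-acetoxy-4-oxopent-2-enoate F1, which is enolized (TBSOTf, Et3N) to tert-butyl (2E,4Z)-5-acetoxy-4-[(tert-butyldimethylsilyl)oxy]penta-2,4-dienoate F2. Intermolecular fluoride-triggered Tsuji–Trost allylation of F2 with allylic acetate 3 (Pd2(dba)3·CHCl3, the same ligand, TBAT, THF) should give tert-butyl (2E,5S,7E,11R)-5-acetoxy-11-hydroxy-4-oxododeca-2,7-dienoate F3. TFA in CH2Cl2 frees (2E,5S,7E,11R)-5-acetoxy-11-hydroxy-4-oxododeca-2,7-dienoic acid F4, and Yamaguchi macrolactonization (2,4,6-trichlorobenzoyl chloride, Et3N, then DMAP, toluene, high dilution) returns to 10.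

Step 6. What may go wrong: poor facial selectivity in either C–S bond formation would give a mixture of the three possible C3/C3' diastereomeric sulfides. The fallback replaces substrate control by catalyst control and builds the sulfide stepwise. It sets out from 10 and returns at 12. Thioacetic acid is added to 10 under a cinchona-derived bifunctional squaramide catalyst (asymmetric sulfa-Michael addition) to give (3S,6S,8E,12R)-3-(acetylsulfanyl)-12-methyl-2,5-dioxo-1-oxacyclododec-8-en-6-yl acetate F5. S-to-N acetyl transfer to cysteamine (cysteamine hydrochloride, NaHCO3, degassed MeOH/H2O, 0 °C) liberates thiol 11, here isolated. Thiol 11 is then added to a second equivalent of 10 under the same catalyst to reach 12.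

Step 8. What may go wrong: retro-sulfa-Michael fragmentation of the β-keto sulfide or methanolysis of the lactones may compete with cleavage of the two acetates. The fallback removes the acetate before sulfur is introduced and carries the free hydroxyl forward. It sets out from 10 and returns at 14. Lipase-catalyzed hydrolysis of 10 (immobilized Candida antarctica lipase B, pH 7 phosphate buffer/acetone) should give (3E,6S,8E,12R)-6-hydroxy-12-methyl-1-oxacyclododeca-3,8-diene-2,5-dione F6. Na2S·9H2O/AcOH as in step 6 then gives, through the non-isolated thiol (3S,6S,8E,12R)-6-hydroxy-12-methyl-3-sulfanyl-1-oxacyclododec-8-ene-2,5-dione F7, the sulfide 3,3'-thiobis[(3S,6S,8E,12R)-6-hydroxy-12-methyl-1-oxacyclododec-8-ene-2,5-dione] F8. Diimide reduction as in step 7 converts F8 directly into 14.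

Further compounds
F1 | step 5 | tert-butyl (E)-5-acetoxy-4-oxopent-2-enoate | CC(=O)OCC(=O)/C=C/C(=O)OC(C)(C)C
F2 | step 5 | tert-butyl (2E,4Z)-5-acetoxy-4-[(tert-butyldimethylsilyl)oxy]penta-2,4-dienoate | CC(C)(C)OC(=O)/C=C/C(O[Si](C)(C)C(C)(C)C)=C/OC(C)=O
F3 | step 5 | tert-butyl (2E,5S,7E,11R)-5-acetoxy-11-hydroxy-4-oxododeca-2,7-dienoate | C[C@@H](O)CC/C=C/C[C@H](OC(C)=O)C(=O)/C=C/C(=O)OC(C)(C)C
F4 | step 5 | (2E,5S,7E,11R)-5-acetoxy-11-hydroxy-4-oxododeca-2,7-dienoic acid | C[C@@H](O)CC/C=C/C[C@H](OC(C)=O)C(=O)/C=C/C(=O)O
F5 | step 6 | (3S,6S,8E,12R)-3-(acetylsulfanyl)-12-methyl-2,5-dioxo-1-oxacyclododec-8-en-6-yl acetate | C[C@@H]1CC/C=C/C[C@H](OC(C)=O)C(=O)C[C@H](SC(C)=O)C(=O)O1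
F6 | step 8 | (3E,6S,8E,12R)-6-hydroxy-12-methyl-1-oxacyclododeca-3,8-diene-2,5-dione | C[C@@H]1CC/C=C/C[C@H](O)C(=O)/C=C/C(=O)O1
F7 | step 8 | (3S,6S,8E,12R)-6-hydroxy-12-methyl-3-sulfanyl-1-oxacyclododec-8-ene-2,5-dione | C[C@@H]1CC/C=C/C[C@H](O)C(=O)C[C@H](S)C(=O)O1
F8 | step 8 | 3,3'-thiobis[(3S,6S,8E,12R)-6-hydroxy-12-methyl-1-oxacyclododec-8-ene-2,5-dione] | C[C@@H]1CC/C=C/C[C@H](O)C(=O)C[C@H](S[C@H]2CC(=O)[C@@H](O)C/C=C/CC[C@@H](C)OC2=O)C(=O)O1
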